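The plan rests on cutting ring A down to an open tetraketide: its six ring carbons plus the depside carbonyl are carried in a diketo-dioxinone. The key step exploits the bond between the ring A carboxyl carbon and the C4 oxygen of ring B. On heating, the dioxinone expels acetone and the ring B 4-hydroxyl adds to the acylketene, creating that C(=O)–O link; an aldol between chain carbons C2 and C7 and loss of water then close and aromatize ring A as a 2,4-dihydroxy-6-pentylbenzoate. The precursors are benzyl 2-heptyl-4-hydroxy-6-methoxybenzoate, itself made by the same annulation with benzyl alcohol as trap, and 2,2-dimethyl-6-(2,4-dioxononyl)-1,3-dioxin-4-one. Selective 4-O-methylation and hydrogenolysis complete the synthesis.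

Key step: step 8

Remark: polyketo compounds are drawn as keto tautomers although they will be largely enolized, and the cyclic aldols 11 and 20 are transient stereoisomer mixtures whose stereocenters vanish on aromatization (the target has no stereochemical element); dianion 6 is made once, in a batch sized for both acylations, so step 7 is run alongside step 2 on the reserved half of that solution and 17 is kept at −20 °C under argon until step 8.

Step 1
Reactants: 1 2,2,6-trimethyl-4H-1,3-dioxin-4-one; 2 acetyl chloride
Product: 4 2,2-dimethyl-6-(2-oxopropyl)-4H-1,3-dioxin-4-one, via lithium dienolate 3 (not isolated)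
Conditions: 1 (2.1 equiv), LiN(SiMe3)2 (2.1 equiv), THF, −78 °C; then 2 (1.0 equiv), −78 °C; then aq NH4Cl
Reagents that add atoms: none
Why: Kinetic deprotonation of the 6-methyl group gives the cross-conjugated dienolate 3, which is C-acylated at its exocyclic γ-carbon in a vinylogous Claisen condensation, the second equivalent of 3 serving as the base that takes up the acidic proton of the product so that it is not acylated again.

Step 2
Reactants: 4 2,2-dimethyl-6-(2-oxopropyl)-4H-1,3-dioxin-4-one; 5 octanoyl chloride
Product: 7 2,2-dimethyl-6-(2,4-dioxoundecyl)-4H-1,3-dioxin-4-one, via dilithium dianion 6 (not isolated)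
Conditions: 4, LiN(i-Pr)2 (2.0 equiv per 4), THF, −78 °C, one batch sized for steps 2 and 7; half of the cold solution of 6 set aside by cannula at −78 °C; to the other half 5 (0.5 equiv per dianion), −78 to −40 °C; then aq NH4Cl
Reagents that add atoms: none
Why: Double deprotonation gives dianion 6, whose last-formed terminal carbanion is its most nucleophilic site, so the acid chloride is attached at the methyl terminus in a dianion Claisen acylation; two equivalents of amide base per ketone leave no free amide to consume the acid chloride, and the twofold excess of dianion absorbs the acidic proton of the new 1,3-diketone in place of a second acylation.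

Step 3
Reactants: 7 2,2-dimethyl-6-(2,4-dioxoundecyl)-4H-1,3-dioxin-4-one; 8 benzyl alcohol
Product: 12 benzyl 2-heptyl-4,6-dihydroxybenzoate, via acylketene 9 (not isolated), via benzyl triketo ester 10 (not isolated), via cyclic aldol 11 (not isolated)
Conditions: 8 (1.5 equiv), PhMe, 110 °C; then Et3N, CH2Cl2, 0 °C to rt; then TFA, rt
Reagents that add atoms: none
Why: Retro-[4+2] loss of acetone gives acylketene 9, which the primary alcohol captures to give triketo ester 10; amine-promoted aldol of the C2 methylene onto the C7 ketone gives 11, and acid-promoted dehydration aromatizes it to the 6-alkyl-2,4-dihydroxybenzoate (ketene generation, trapping and aldol aromatization, which also rehearses the key-step protocol on cheap material).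

Step 4
Reactants: 12 benzyl 2-heptyl-4,6-dihydroxybenzoate
Product: 13 benzyl 4-(allyloxy)-2-heptyl-6-hydroxybenzoate
Conditions: allyl bromide (1.05 equiv), K2CO3 (1.1 equiv), acetone, rt to 40 °C
Reagents that add atoms: allyl bromide, C=CCBr
Why: The 4-hydroxyl, para to the ester and free of hydrogen bonding, is the more acidic and more accessible phenol, so a Williamson etherification with about one equivalent of allyl bromide and a mild carbonate base should stop at the mono-ether and leave the chelated 6-hydroxyl untouched.

Step 5
Reactants: 13 benzyl 4-(allyloxy)-2-heptyl-6-hydroxybenzoate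
Product: 14 benzyl 4-(allyloxy)-2-heptyl-6-methoxybenzoate
Conditions: MeI (3 equiv), K2CO3 (2 equiv), DMF, 50 °C
Reagents that add atoms: iodomethane, CI
Why: With the para oxygen blocked, forcing Williamson conditions break the hydrogen bond and methylate the remaining ortho hydroxyl, while the benzyl ester and the allyl ether are inert and 50 °C lies far below the onset of aromatic Claisen rearrangement.

Step 6
Reactants: 14 benzyl 4-(allyloxy)-2-heptyl-6-methoxybenzoate
Product: 15 benzyl 2-heptyl-4-hydroxy-6-methoxybenzoate
Conditions: Pd(PPh3)4 (5 mol%), morpholine (3 equiv), THF, rt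
Reagents that add atoms: none
Why: Zerovalent palladium ionizes the allyl aryl ether to a π-allylpalladium species and the phenoxide (Tsuji–Trost deallylation), and morpholine removes the allyl group irreversibly, conditions under which the benzyl ester and the methyl ether should stay intact.

Step 7
Reactants: 4 2,2-dimethyl-6-(2-oxopropyl)-4H-1,3-dioxin-4-one; 16 hexanoyl chloride
Product: 17 2,2-dimethyl-6-(2,4-dioxononyl)-4H-1,3-dioxin-4-one
Conditions: reserved half of the THF solution of dianion 6 (from 4 and LiN(i-Pr)2 in step 2), −78 °C; 16 (0.5 equiv per dianion), −78 to −40 °C; then aq NH4Cl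
Reagents that add atoms: none
Why: The dianion Claisen acylation of step 2 is repeated on the reserved portion of the same dianion solution, so the dianion is not generated again, and hexanoyl chloride as the limiting electrophile attaches at the terminal carbon of 6 the acyl group that becomes C7 and the pentyl chain of ring A.

Step 8
Reactants: 15 benzyl 2-heptyl-4-hydroxy-6-methoxybenzoate; 17 2,2-dimethyl-6-(2,4-dioxononyl)-4H-1,3-dioxin-4-one
Product: 21 benzyl 4-[(2,4-dihydroxy-6-pentylbenzoyl)oxy]-2-heptyl-6-methoxybenzoate, via acylketene 18 (not isolated), via triketo aryl ester 19 (not isolated), via cyclic aldol 20 (not isolated)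
Conditions: 15 (1.0 equiv, 0.5 M), PhMe, 110 °C, slow addition of 17 (1.3 equiv); then Et3N (1.0 equiv), CH2Cl2, 0 °C to rt; then TFA (excess), rt
Reagents that add atoms: none
Why: Near 110 °C the dioxinone ring of 17 fragments in a retro-[4+2] sense to acetone and acylketene 18, and the single free hydroxyl of 15 (on C4 of ring B) adds to the ketene carbon through a six-membered hydrogen-transfer transition state, forming the depside C(=O)–O bond and giving triketo aryl ester 19. Et3N then enolizes the chain, and C2, activated by both the ester and the C3 ketone, attacks the C7 ketone in a 6-exo-trig aldol closure (enolendo through the C3 enolate or enolexo through the ester enolate, both favourable) to give 20; TFA-promoted loss of water and enolization of the C3 and C5 carbonyls aromatize the new carbocycle to ring A with hydroxyls at C2 and C4 and the pentyl group at C6. The closest known reaction type is the thermolysis of diketo-dioxinones with capture of the acylketene by alcohols and aldol aromatization to 6-alkyl-2,4-dihydroxybenzoates, together with the routine acylation of phenols by dioxinone-derived acylketenes. The two stereocenters of 20 form without control and are erased on aromatization, so the step has no stereochemical demand. It needs two selectivities: intermolecular capture must outrun attack on the ketene by its own enol oxygen (pyranone formation), which a high phenol concentration and slow addition of 17 should secure, and the C2-to-C7 aldol must outrun lactonization or Claisen-type closure with loss of the aryloxide, which a weak amine base at 0 °C in a non-nucleophilic medium followed by acid should secure. Regiochemistry is fixed by the chain itself, because the pentyl-bearing ketone is C7 and only the C2–C7 bond gives a six-membered carbocycle with the ester carbon outside the ring, while 15 offers a single hydroxyl and a benzyl ester that ketenes do not touch.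

Step 9
Reactants: 21 benzyl 4-[(2,4-dihydroxy-6-pentylbenzoyl)oxy]-2-heptyl-6-methoxybenzoate
Product: 22 benzyl 2-heptyl-4-[(2-hydroxy-4-methoxy-6-pentylbenzoyl)oxy]-6-methoxybenzoate
Conditions: MeI (1.1 equiv), K2CO3 (1.1 equiv), acetone, rt
Reagents that add atoms: iodomethane, CI
Why: The 4-hydroxyl of ring A is not hydrogen-bonded and is the more acidic phenol, whereas the 2-hydroxyl is locked in a chelate with the depside carbonyl, so a Williamson methylation with about one equivalent of MeI and a heterogeneous weak base at room temperature should be site-selective and should not cleave the aryl ester.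

Step 10
Reactants: 22 benzyl 2-heptyl-4-[(2-hydroxy-4-methoxy-6-pentylbenzoyl)oxy]-6-methoxybenzoate
Product: 23 2-heptyl-4-[(2-hydroxy-4-methoxy-6-pentylbenzoyl)oxy]-6-methoxybenzoic acid
Conditions: H2 (1 atm), Pd/C (10 wt%), EtOAc, rt
Reagents that add atoms: none
Why: Catalytic hydrogenolysis cleaves only the benzylic C–O bond of the ester under neutral conditions, which should leave the depside ester, the aryl methyl ethers and the phenol intact and release the carboxylic acid as the target.

Compound list
1 | 2,2,6-trimethyl-4H-1,3-dioxin-4-one | CC1=CC(=O)OC(C)(C)O1 | starting material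
2 | acetyl chloride | CC(=O)Cl | starting material
3 | lithium dienolate of 1 (lithium 2,2-dimethyl-6-methylidene-6H-1,3-dioxin-4-olate) | C=C1C=C(O[Li])OC(C)(C)O1 | intermediate
4 | 2,2-dimethyl-6-(2-oxopropyl)-4H-1,3-dioxin-4-one | CC(=O)CC1=CC(=O)OC(C)(C)O1 | intermediate
5 | octanoyl chloride | CCCCCCCC(=O)Cl | starting material
6 | dilithium dianion of 4 (bis-enolate at the ring-side methylene and the terminal methyl) | C=C(O[Li])C=C1C=C(O[Li])OC(C)(C)O1 | intermediate
7 | 2,2-dimethyl-6-(2,4-dioxoundecyl)-4H-1,3-dioxin-4-one | CCCCCCCC(=O)CC(=O)CC1=CC(=O)OC(C)(C)O1 | intermediate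
8 | benzyl alcohol | OCc1ccccc1 | starting material
9 | 3,5,7-trioxotetradec-1-en-1-one (acylketene) | CCCCCCCC(=O)CC(=O)CC(=O)C=C=O | intermediate
10 | benzyl 3,5,7-trioxotetradecanoate | CCCCCCCC(=O)CC(=O)CC(=O)CC(=O)OCc1ccccc1 | intermediate
11 | benzyl 2-heptyl-2-hydroxy-4,6-dioxocyclohexane-1-carboxylate (stereoisomer mixture) | CCCCCCCC1(O)CC(=O)CC(=O)C1C(=O)OCc1ccccc1 | intermediate
12 | benzyl 2-heptyl-4,6-dihydroxybenzoate | CCCCCCCc1cc(O)cc(O)c1C(=O)OCc1ccccc1 | intermediate
13 | benzyl 4-(allyloxy)-2-heptyl-6-hydroxybenzoate | CCCCCCCc1cc(OCC=C)cc(O)c1C(=O)OCc1ccccc1 | intermediate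
14 | benzyl 4-(allyloxy)-2-heptyl-6-methoxybenzoate | CCCCCCCc1cc(OCC=C)cc(OC)c1C(=O)OCc1ccccc1 | intermediate
15 | benzyl 2-heptyl-4-hydroxy-6-methoxybenzoate | CCCCCCCc1cc(O)cc(OC)c1C(=O)OCc1ccccc1 | intermediate
16 | hexanoyl chloride | CCCCCC(=O)Cl | starting material
17 | 2,2-dimethyl-6-(2,4-dioxononyl)-4H-1,3-dioxin-4-one | CCCCCC(=O)CC(=O)CC1=CC(=O)OC(C)(C)O1 | intermediate
18 | 3,5,7-trioxododec-1-en-1-one (acylketene) | CCCCCC(=O)CC(=O)CC(=O)C=C=O | intermediate
19 | benzyl 2-heptyl-6-methoxy-4-[(3,5,7-trioxododecanoyl)oxy]benzoate | CCCCCCCc1cc(OC(=O)CC(=O)CC(=O)CC(=O)CCCCC)cc(OC)c1C(=O)OCc1ccccc1 | intermediate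
20 | benzyl 2-heptyl-4-{[(2-hydroxy-4,6-dioxo-2-pentylcyclohexyl)carbonyl]oxy}-6-methoxybenzoate (stereoisomer mixture) | CCCCCCCc1cc(OC(=O)C2C(=O)CC(=O)CC2(O)CCCCC)cc(OC)c1C(=O)OCc1ccccc1 | intermediate
21 | benzyl 4-[(2,4-dihydroxy-6-pentylbenzoyl)oxy]-2-heptyl-6-methoxybenzoate | CCCCCCCc1cc(OC(=O)c2c(O)cc(O)cc2CCCCC)cc(OC)c1C(=O)OCc1ccccc1 | intermediate
22 | benzyl 2-heptyl-4-[(2-hydroxy-4-methoxy-6-pentylbenzoyl)oxy]-6-methoxybenzoate | CCCCCCCc1cc(OC(=O)c2c(O)cc(OC)cc2CCCCC)cc(OC)c1C(=O)OCc1ccccc1 | intermediate
23 | 2-heptyl-4-[(2-hydroxy-4-methoxy-6-pentylbenzoyl)oxy]-6-methoxybenzoic acid (CNP0518349.0) | CCCCCCCc1cc(OC(=O)c2c(O)cc(OC)cc2CCCCC)cc(OC)c1C(=O)O | target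

Total step count: 10
Longest linear sequence: 9 steps (1, 2, 3, 4, 5, 6, 8, 9, 10; the hexanoyl acylation is a one-step side branch fed by the shared dianion batch)

Steps most likely to fail

Highest risk: Step 8. In step 8 two processes could divert the material. The acylketene could be captured by its own enol oxygen faster than by the electron-poor phenol. After capture, the chain could close with expulsion of the aryloxide (lactonization or Claisen-type C-acylation) faster than the aldol. The fallback sets out from 17, uses 15, and comes back to the route at 22, so that the selective O-methylation of the main route is no longer needed. Treatment of 17 with Et3N in CH2Cl2 at room temperature, without heating, would aromatize the chain with the dioxinone retained and give 7-hydroxy-2,2-dimethyl-5-pentyl-4H-1,3-benzodioxin-4-one F1, in which the acetonide masks the hydroxyl ortho to the carbonyl. Methylation of the only free phenol (MeI, K2CO3, acetone) would give 7-methoxy-2,2-dimethyl-5-pentyl-4H-1,3-benzodioxin-4-one F2. Hydrolysis with KOH in aqueous DMSO and cold acidification would give 2-hydroxy-4-methoxy-6-pentylbenzoic acid F3. Condensation of this acid with phenol 15 through its mixed anhydride, made with (CF3CO)2O in toluene at room temperature (the classical depside esterification), would then give 22.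

Second risk: Step 2. In step 2 proton transfer from the newly formed 1,3-diketone to unreacted dianion, and O-acylation or double acylation by the very reactive acid chloride, could erode the conversion; the sister acylation with hexanoyl chloride carries the same risk. The fallback sets out from 4 and comes back at 7, replacing the acylation by an aldol addition and an oxidation. Dianion 6 (one equivalent, made as before) would add through its terminal carbon to octanal at −78 °C. The adduct is a non-acidic alkoxide that cannot react further, and work-up would give racemic 6-(4-hydroxy-2-oxoundecyl)-2,2-dimethyl-4H-1,3-dioxin-4-one F4. Oxidation of the secondary alcohol with Dess–Martin periodinane in CH2Cl2 would give 7. Run with hexanal, the same two operations would pass through racemic 6-(4-hydroxy-2-oxononyl)-2,2-dimethyl-4H-1,3-dioxin-4-one F5 and come back at 17.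

Third risk: Step 9. In step 9 site selectivity could be lost through methylation of the chelated hydroxyl as well, or the phenoxide formed under basic conditions could trigger acyl transfer or cleavage at the activated aryl ester. The fallback sets out from 21 and comes back at 22, replacing phenoxide alkylation by a Mitsunobu etherification (PPh3, diisopropyl azodicarboxylate, MeOH, THF, 0 °C). Here methanol, not the phenol, is activated as an alkoxyphosphonium ion, no carbonate base is present, and only the more acidic non-chelated 4-hydroxyl should be ionized and methylated. This detour makes no new compound, hence the entry F0.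

Further compounds
F1 | step 8 | 7-hydroxy-2,2-dimethyl-5-pentyl-4H-1,3-benzodioxin-4-one | CCCCCc1cc(O)cc2OC(C)(C)OC(=O)c12
F2 | step 8 | 7-methoxy-2,2-dimethyl-5-pentyl-4H-1,3-benzodioxin-4-one | CCCCCc1cc(OC)cc2OC(C)(C)OC(=O)c12
F3 | step 8 | 2-hydroxy-4-methoxy-6-pentylbenzoic acid | CCCCCc1cc(OC)cc(O)c1C(=O)O
F4 | step 2 | racemic 6-(4-hydroxy-2-oxoundecyl)-2,2-dimethyl-4H-1,3-dioxin-4-one | CCCCCCCC(O)CC(=O)CC1=CC(=O)OC(C)(C)O1
F5 | step 2 | racemic 6-(4-hydroxy-2-oxononyl)-2,2-dimethyl-4H-1,3-dioxin-4-one | CCCCCC(O)CC(=O)CC1=CC(=O)OC(C)(C)O1
F0 | step 9 | none | none
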